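I read the substrate first.

| flask | substrate | gas phase | remark | time |
|---|---|---|---|---|
| north-west | 25 mM | 4.8 mM (held) | the very flask that is asked about, followed so far |  |
| south-west | 38 mM | 4.8 mM (held) | run made earlier |  |
| flask | 25 mM | 4.8 mM (held) |  | 30 min |

| run | time / min | target / % | substrate / % |
|---|---|---|---|
| north-west | 0.667 | 1.7 | 98.9 |
| north-west | 1.33 | 4.4 | 96.4 |
| north-west | 2.00 | 4.1 | 94.6 |
| north-west | 3.00 | 6.2 | 90.7 |
| north-west | 5.00 | 11.4 | 87.2 |
| north-west | 10.0 | 12.9 | 77.0 |
| south-west | 1.50 | 3.6 | 96.5 |
| south-west | 3.00 | 4.3 | 92.2 |
| south-west | 5.00 | 9.3 | 90.2 |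
| south-west | 8.00 | 10.7 | 85.0 |
| south-west | 12.0 | 11.5 | 81.2 |
| south-west | 20.0 | 10.0 | 70.2 |

(each reading ± 1 percentage point)

- percent here means substrate units held: one side product counts as two
- at the start none of the gas is dissolved
- steps that have been proposed: gas phase <-> dissolved gas; substrate + dissolved gas <-> target; dissolved gas + target -> over-reacted product; substrate + target -> side product

- Thursday's: doubling the transfer coefficient of the gas phase, all else as stated
- Sunday's: doubling the saturation concentration of gas phase, all else as stated

- how much target there is at 30 min, in percent of the substrate charged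
- the change that raises the amount of target at 30 min, in percent of the substrate charged most ("none" if none brings more than 2 percentage points) (Thursday's / Sunday's / none)
- amount of target at 30 min, in percent of the substrate charged, after Sunday's

The north-west flask kept 77.0 % of its substrate at 10.0 min. The south-west flask kept 70.2 % at 20.0 min, but it had a larger charge. So I took the logarithm of one over each fraction kept, divided it by the time and multiplied by the charge. North-west gave 0.653 mM min⁻¹, my loss number: the charge times the pseudo-first-order constant of substrate loss, as read from that run's last reading. South-west gave 0.672 mM min⁻¹, nearly the same.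

So I reckoned 45.7 % of the substrate left in the asked flask at 30 min. The last north-west reading gave a target-to-substrate ratio of 0.168, so I expected 7.68 % target. If a change doubled the loss number, the fraction left was squared, and at the same ratio I reckoned target at 3.51 %. So I chose none.

The forecast said 8 %, 5 % after Sunday's, and none. It held that more gas “burns substrate faster at the same ratio”. My reckoned figure for a doubled loss number stood below the forecast's figure for Sunday's.

The flask gave 10.3 %, 5.79 % after Sunday's, and none.

    gas phase ⇌ dissolved gas, rate k1*(csat - [dissolved gas]) (kL = 0.00330 s⁻¹)
    substrate + dissolved gas ⇌ target (K = 190 M⁻¹, k = 4.00 M⁻¹ s⁻¹)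
    dissolved gas + target → over-reacted product (k = 1.90 M⁻¹ s⁻¹)
    substrate + target → side product (k = 0.00660 M⁻¹ s⁻¹)

In the asked flask, target reached 7.35 % by 3.00 min, while dissolved gas stood at 0.533 mM. At 30.0 min, with dissolved gas at 1.23 mM, over-reacted product held 37.1 %, and target was made at 0.886 of the rate it was used up. The flask kept 48 % substrate against my 45.7 %. In the neighbour flask with 42 mM substrate, the loss number gave 62.7 % left, and that flask kept 62 %.

The runs stem from a simulated flask for an exercise, and the scatter is random.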